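**Assumption:** the target has no stereocentre, so "single enantiomer" is taken to mean the single (E,E) geometric isomer (E enone, E geranyl alkene). "Geranyl" below means (2E)-3,7-dimethylocta-2,6-dien-1-yl.

## Retrosynthetic overview

- Target 17 ⇒ bis-MOM chalcone 16 (acid-labile protection only); the Cα–Cβ enone bond is cut by a Claisen–Schmidt (crossed aldol) condensation into methyl ketone 12 and aldehyde 14.
- Ketone 12 ⇒ salicylaldehyde 9 (MOM protection, MeMgBr addition, oxidation); 9 ⇒ phenol 8 by phenol-directed ortho-formylation at the only free ortho position.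
- Phenol 8 ⇒ MOM ether 3 of 3-methoxyphenol plus geranyl bromide 4, joined by directed ortho-metalation and copper-mediated allylation at the carbon between the two oxygens.
- No ring is formed: both benzene rings are bought (3-methoxyphenol for ring A, 4-hydroxybenzaldehyde for ring B).

## Route

**Step 1**
Reactants: 1 3-methoxyphenol
Product: 3 1-methoxy-3-(methoxymethoxy)benzene
Conditions: NaH, THF/DMF, 0 °C; MOMCl, 0 °C to rt
Reagents that add atoms: chloromethyl methyl ether (MOMCl), COCCl
Why: Williamson-type O-alkylation of the sodium phenoxide with a very reactive α-chloro ether installs the MOM group that later directs the metalation.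

**Step 2**
Reactants: 3 1-methoxy-3-(methoxymethoxy)benzene; 4 geranyl bromide [(2E)-1-bromo-3,7-dimethylocta-2,6-diene]
Product: 7 2-geranyl-1-methoxy-3-(methoxymethoxy)benzene, via aryllithium 5 (not isolated), via arylcopper 6 (not isolated)
Conditions: n-BuLi, THF, 0 °C to rt; CuBr·SMe2, −40 °C; then 4, −40 °C to rt
Reagents that add atoms: none
Why: Directed ortho-metalation occurs at C2, the position activated cooperatively by OMe and OMOM, and the derived monovalent copper aryl is allylated by SN2 displacement so the E alkene of 4 is kept (no stereocentre formed).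

**Step 3**
Reactants: 7 2-geranyl-1-methoxy-3-(methoxymethoxy)benzene
Product: 8 2-geranyl-3-methoxyphenol
Conditions: p-TsOH·H2O (cat.), MeOH, 40 °C
Reagents that add atoms: none
Why: Mild acid-catalysed acetal methanolysis removes the MOM group without touching the trisubstituted alkenes, freeing the phenol needed to direct the next step.

**Step 4**
Reactants: 8 2-geranyl-3-methoxyphenol
Product: 9 3-geranyl-2-hydroxy-4-methoxybenzaldehyde
Conditions: MgCl2 (anhydrous), Et3N, (CH2O)n, MeCN, reflux
Reagents that add atoms: paraformaldehyde (reacting as formaldehyde), C=O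
Why: Casnati–Skattebøl ortho-formylation delivers formaldehyde within a magnesium phenoxide chelate to the only free ortho carbon (also para to OMe), and a second formaldehyde oxidises the hydroxymethyl intermediate by hydride transfer.

**Step 5**
Reactants: 9 3-geranyl-2-hydroxy-4-methoxybenzaldehyde
Product: 10 3-geranyl-4-methoxy-2-(methoxymethoxy)benzaldehyde
Conditions: NaH, DMF, 0 °C; MOMCl, 0 °C to rt
Reagents that add atoms: chloromethyl methyl ether (MOMCl), COCCl
Why: Williamson O-alkylation of the fully deprotonated, hydrogen-bonded phenol masks it so that the Grignard addition, the oxidation and the aldol run cleanly and flavanone closure is impossible.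

**Step 6**
Reactants: 10 3-geranyl-4-methoxy-2-(methoxymethoxy)benzaldehyde
Product: 11 rac-1-[3-geranyl-4-methoxy-2-(methoxymethoxy)phenyl]ethanol
Conditions: MeMgBr, THF, 0 °C; aq. NH4Cl
Reagents that add atoms: methylmagnesium bromide, C[Mg]Br
Why: Grignard 1,2-addition to the aldehyde gives the carbinol, whose new stereocentre is formed racemic and is erased in step 7.

**Step 7**
Reactants: 11 rac-1-[3-geranyl-4-methoxy-2-(methoxymethoxy)phenyl]ethanol
Product: 12 1-[3-geranyl-4-methoxy-2-(methoxymethoxy)phenyl]ethanone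
Conditions: Dess–Martin periodinane, pyridine, CH2Cl2, 0 °C to rt
Reagents that add atoms: none
Why: Dess–Martin oxidation converts the secondary benzylic alcohol to the methyl ketone under near-neutral conditions that spare the MOM ether and both alkenes.

**Step 8**
Reactants: 13 4-hydroxybenzaldehyde
Product: 14 4-(methoxymethoxy)benzaldehyde
Conditions: NaH, DMF, 0 °C; MOMCl, 0 °C to rt
Reagents that add atoms: chloromethyl methyl ether (MOMCl), COCCl
Why: Williamson O-alkylation masks the phenol, whose phenoxide would otherwise deactivate the aldehyde in the aldol step.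

**Step 9**
Reactants: 12 1-[3-geranyl-4-methoxy-2-(methoxymethoxy)phenyl]ethanone; 14 4-(methoxymethoxy)benzaldehyde
Product: 16 (2E)-1-[3-geranyl-4-methoxy-2-(methoxymethoxy)phenyl]-3-[4-(methoxymethoxy)phenyl]prop-2-en-1-one, via β-hydroxy ketone 15 (not isolated)
Conditions: KOH, EtOH/H2O, rt, 24–48 h
Reagents that add atoms: none
Why: Claisen–Schmidt crossed aldol condensation of the ketone enolate with a non-enolisable aldehyde, followed by E1cB dehydration, gives the thermodynamically favoured E enone; the racemic carbinol centre of 15 is lost.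

**Step 10**
Reactants: 16 (2E)-1-[3-geranyl-4-methoxy-2-(methoxymethoxy)phenyl]-3-[4-(methoxymethoxy)phenyl]prop-2-en-1-one
Product: 17 xanthoangelol F
Conditions: 3 M aq. HCl/MeOH (1:5), rt to 40 °C
Reagents that add atoms: none
Why: Acid-catalysed MOM acetal cleavage frees both phenols (the 2'-OMOM group next to the carbonyl goes fastest) under conditions mild enough to leave the enone and the geranyl chain with their E geometry.

## Compound list

1 | 3-methoxyphenol | COc1cccc(O)c1 | starting material
3 | 1-methoxy-3-(methoxymethoxy)benzene | COCOc1cccc(OC)c1 | intermediate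
4 | geranyl bromide, (2E)-1-bromo-3,7-dimethylocta-2,6-diene | BrC/C=C(\C)CCC=C(C)C | starting material
5 | [2-methoxy-6-(methoxymethoxy)phenyl]lithium | [Li]c1c(OC)cccc1OCOC | intermediate
6 | [2-methoxy-6-(methoxymethoxy)phenyl]copper | [Cu]c1c(OC)cccc1OCOC | intermediate
7 | 2-[(2E)-3,7-dimethylocta-2,6-dien-1-yl]-1-methoxy-3-(methoxymethoxy)benzene | COCOc1cccc(OC)c1C/C=C(\C)CCC=C(C)C | intermediate
8 | 2-[(2E)-3,7-dimethylocta-2,6-dien-1-yl]-3-methoxyphenol | COc1cccc(O)c1C/C=C(\C)CCC=C(C)C | intermediate
9 | 3-[(2E)-3,7-dimethylocta-2,6-dien-1-yl]-2-hydroxy-4-methoxybenzaldehyde | COc1ccc(C=O)c(O)c1C/C=C(\C)CCC=C(C)C | intermediate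
10 | 3-[(2E)-3,7-dimethylocta-2,6-dien-1-yl]-4-methoxy-2-(methoxymethoxy)benzaldehyde | COCOc1c(C=O)ccc(OC)c1C/C=C(\C)CCC=C(C)C | intermediate
11 | rac-1-{3-[(2E)-3,7-dimethylocta-2,6-dien-1-yl]-4-methoxy-2-(methoxymethoxy)phenyl}ethanol | COCOc1c(C(C)O)ccc(OC)c1C/C=C(\C)CCC=C(C)C | intermediate
12 | 1-{3-[(2E)-3,7-dimethylocta-2,6-dien-1-yl]-4-methoxy-2-(methoxymethoxy)phenyl}ethanone | COCOc1c(C(C)=O)ccc(OC)c1C/C=C(\C)CCC=C(C)C | intermediate
13 | 4-hydroxybenzaldehyde | O=Cc1ccc(O)cc1 | starting material
14 | 4-(methoxymethoxy)benzaldehyde | COCOc1ccc(C=O)cc1 | intermediate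
15 | rac-1-{3-[(2E)-3,7-dimethylocta-2,6-dien-1-yl]-4-methoxy-2-(methoxymethoxy)phenyl}-3-hydroxy-3-[4-(methoxymethoxy)phenyl]propan-1-one | COCOc1ccc(cc1)C(O)CC(=O)c1ccc(OC)c(C/C=C(\C)CCC=C(C)C)c1OCOC | intermediate
16 | (2E)-1-{3-[(2E)-3,7-dimethylocta-2,6-dien-1-yl]-4-methoxy-2-(methoxymethoxy)phenyl}-3-[4-(methoxymethoxy)phenyl]prop-2-en-1-one | COCOc1ccc(/C=C/C(=O)c2ccc(OC)c(C/C=C(\C)CCC=C(C)C)c2OCOC)cc1 | intermediate
17 | xanthoangelol F, (2E)-1-{3-[(2E)-3,7-dimethylocta-2,6-dien-1-yl]-2-hydroxy-4-methoxyphenyl}-3-(4-hydroxyphenyl)prop-2-en-1-one | COc1ccc(C(=O)/C=C/c2ccc(O)cc2)c(O)c1C/C=C(\C)CCC=C(C)C | target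

## Summary

Total step count: 10. Longest linear sequence: 9 steps (steps 1–7, 9 and 10 from 3-methoxyphenol); step 8 is a one-step side branch.

**Steps most likely to fail**

Step 2 (ortho-metalation and allylation). The risks are incomplete lithiation, SN2' attack giving the linalyl-type isomer, and Wurtz coupling of the bromide. The fallback sets out from 3 and comes back at 7. Compound 3 is lithiated as before to 5, which is trapped with 2-isopropoxy-4,4,5,5-tetramethyl-1,3,2-dioxaborolane to give the isolable boronate 2-[2-methoxy-6-(methoxymethoxy)phenyl]-4,4,5,5-tetramethyl-1,3,2-dioxaborolane F1. F1 is then joined to geranyl bromide 4 by an allyl–aryl Suzuki–Miyaura coupling (zerovalent palladium from Pd2(dba)3 and SPhos, K3PO4, THF/H2O, 40 °C). The π-allyl palladium intermediate takes the aryl group at its less hindered terminus with E geometry retained, giving 7.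

Step 4 (magnesium-mediated ortho-formylation). The hindered, electron-rich phenol may react sluggishly or give diarylmethane by-products. The fallback sets out from 7 and comes back at 10, so steps 3 to 5 are skipped. The MOM ether 7 is lithiated ortho to the OMOM group (sec-BuLi, TMEDA, THF, −78 °C) to give {3-[(2E)-3,7-dimethylocta-2,6-dien-1-yl]-4-methoxy-2-(methoxymethoxy)phenyl}lithium F2, which is formylated with DMF to give 10. The low temperature favours chelation-controlled ring lithiation over removal of the benzylic-allylic proton.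

Step 10 (final acid deprotection). The freed 2'-OH could add to the geranyl alkene (chroman) or to the enone (flavanone), or methanol could add to an alkene. The fallback sets out from 9, uses 13, and comes back at 17 with no protecting group and no acid at the end. Salicylaldehyde 9 is treated with excess MeMgBr (THF, 0 °C) to give rac-2-[(2E)-3,7-dimethylocta-2,6-dien-1-yl]-6-(1-hydroxyethyl)-3-methoxyphenol F3. The benzylic alcohol of F3 is oxidised with activated MnO2 (CH2Cl2, rt) to 1-{3-[(2E)-3,7-dimethylocta-2,6-dien-1-yl]-2-hydroxy-4-methoxyphenyl}ethanone F4. F4 is condensed directly with unprotected 4-hydroxybenzaldehyde 13 in a Claisen–Schmidt aldol (60% aq. KOH, EtOH, rt, 48–72 h; neutralised cold with dilute acid) to give 17, at the cost of a slower, lower-yielding condensation.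

## Further compounds

F1 | step 2 | 2-[2-methoxy-6-(methoxymethoxy)phenyl]-4,4,5,5-tetramethyl-1,3,2-dioxaborolane | COCOc1cccc(OC)c1B1OC(C)(C)C(C)(C)O1
F2 | step 4 | {3-[(2E)-3,7-dimethylocta-2,6-dien-1-yl]-4-methoxy-2-(methoxymethoxy)phenyl}lithium | [Li]c1ccc(OC)c(C/C=C(\C)CCC=C(C)C)c1OCOC
F3 | step 10 | rac-2-[(2E)-3,7-dimethylocta-2,6-dien-1-yl]-6-(1-hydroxyethyl)-3-methoxyphenol | COc1ccc(C(C)O)c(O)c1C/C=C(\C)CCC=C(C)C
F4 | step 10 | 1-{3-[(2E)-3,7-dimethylocta-2,6-dien-1-yl]-2-hydroxy-4-methoxyphenyl}ethanone | COc1ccc(C(C)=O)c(O)c1C/C=C(\C)CCC=C(C)C
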